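## Structural features

The target is a hexacyclic stilbenoid: a benzene ring A with a single hydrogen (on A2) carries two 2-(4-hydroxyphenyl)-3-aryl-2,3-dihydrobenzofurans, one through O–A1 and C-b–A6 and one through O–A3 and C-d–A4, and a seven-membered ring that runs A6, C-b, two adjacent carbons of the resorcinol ring C, C-c, CH2, A5. C-c bears the 2,4-dihydroxyphenyl ring B, and C-d bears a second, free 3,5-dihydroxyphenyl ring. The five stereocentres form two adjacent trans pairs, C-a/C-b (S,S) and C-d/C-e (R,R), and the single centre C-c (S), which sits 1,4 to C-b across ring C. The two dihydrofurans are mirror images of each other about the line through A2 and A5, so the compound that lacks the C-c–ring C bond is meso and its two resorcinol rings are enantiotopic; the chirality of the target lies only in which of them is bonded to C-c. This is the real difficulty: the two furans must be made in opposite absolute senses, and when the seven-membered ring closes the two resorcinol rings must differ chemically, or the enantiomeric purity built earlier is lost. Fragile are the eight phenols, the electron-rich rings (oxidants, electrophiles), the benzylic aryl ether bonds C-a–O and C-e–O, which ionise under acid, and the doubly benzylic C–H bonds at C-b, C-c and C-d, which rule out a late radical functionalisation. A hand-built geometric model of the fused system places ring B at C-c pseudo-axial, turned away from the oxygen of ring C ortho to C-c and on the face of the C-b hydrogen, so C-c is the centre that substrate control should set. The key step exploits the C-d/C-e dihydrofuran: with its oxygen on A3, C-d on A4 and the aryl-bearing C-e, it is the ring-contracted isomer of a flavanone in which C-e is C2, C-d is C3 and A4 is the carbon that migrates from the carbonyl carbon to C3, leaving a carboxyl group on C-d as the handle for the resorcinol ring.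

## Logic of the disconnections

39 from 38 and 37 (six O–CH3 bonds, two O–S bonds). The phenols are uncovered last because free phenols would not survive the oxidative and Lewis-acidic steps. The sulfonates are cut first, from 37, where no other phenol is present and hot hydroxide is harmless; the six methyl ethers are cut from 38. The demand on the forward steps is that the Lewis acid does not open the two benzylic aryl ethers irreversibly.

37 from 36 (C-c–ring C bond). This bond closes the seven-membered ring and creates C-c; cutting it leaves a stilbene whose double-bond geometry does not matter. Forward, a cation at C-c, stabilised by ring B, is attacked by the ortho carbon of ring C. The demand is twofold: only ring C may attack, which is why the aryl group on C-d in 36 carries two sulfonate groups and ring C two methoxy groups; and the face of the cation must be chosen by the strain between ring B and the ortho methoxy group of ring C.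

36 from 32 and 34, 34 from 33, 32 from 31, 31 from 30 (the CH=CH bond, then redox and ester changes at the A5 carbon). Cutting the double bond gives a ring A aldehyde and a benzylic phosphonium salt from a commercial alcohol. The A5 carbon is carried from 1 as a protected alcohol, so the price is one reduction and one oxidation. The demand is that a hindered aldehyde accepts a semi-stabilised ylide.

30 from 28 and 14, 28 from 27 (C-b–ring C bond). Ring C is attached by decarboxylative arylation, so that C-b is made as an ester-bearing carbon and the resorcinol ring comes from a simple aryl iodide. The forward step must capture the C-b radical on the face away from the C-a aryl group and must leave the aryl sulfonates alone.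

27 from 23, 23 from 22 and 7, 22 from 20, 20 from 18 (A6–C-b bond; C-a–aryl bond; the pyranone carbons; the A6–acyl bond). The first dihydrofuran is traced to a second flavanone by the same ring contraction as in the key step, and that flavanone to a chromone and an arylboronic acid. The reason is absolute control: C-a is set by the catalyst, with the enantiomer of the ligand used for C-e, and C-b follows C-a. The demands are acylation at A6 and not at A2, and survival of the existing dihydrofuran under Lewis acid and under the iodine oxidant.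

18 from 13 and 16, 16 from 15, 15 from 14 (C-d–aryl bond; O–S and O–C bonds of the aryl partner). The resorcinol ring on C-d enters as its bis-sulfonate. This costs two steps on the aryl iodide and one deprotection, and it buys three things: the ring cannot be acylated in the step to 20, cannot be attacked by the oxidant in the step to 27, and cannot compete for the C-c cation in the step to 37.

13 from 12, 12 from 8 (C-d–A4 bond; key step). The dihydrofuran with two stereocentres is reduced to a flavanone with one. The demands are that ring A migrates in preference to the C2 aryl group and that C2 keeps its configuration. In 8 the C5 carbon is already at the alcohol oxidation level, because a methyl group there could not be functionalised later next to the benzylic hydrogens at C-d and C-e; the C7 oxygen is a methyl ether, which is removed later by chelation to the A6 ketone.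

8 from 6 and 7, 6 from 4, 4 from 2, 2 from 1 (C-e–aryl bond; pyranone carbons; acetyl–ring bond; ester). A catalytic conjugate arylation of a chromone sets C-e. The chromone comes from an ortho-hydroxy acetophenone, and that from acylation of a symmetrical resorcinol dimethyl ether, in which the two reactive positions are equivalent.

## Other disconnections considered

Alternative 1: The cut removes three bonds of ring A at once (between ring atoms A1 and A2, A3 and A4, A1 and A6), so that ring A is made last from the open-chain diazo enone, compound A1. Forward, light converts the diazo ketone of compound A1 into a vinylketene (Wolff rearrangement), which adds to the tethered ethynyl ether, opens to a dienylketene and closes by 6π electrocyclisation to the phenol, compound A2; the tether makes the C-d/C-e dihydrofuran in the same event.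
- In its favour: ring A is formed fully substituted, so there is no question of ring atom A2 against A6 in an electrophilic substitution. On this regiochemical point it is better than the chosen plan, which relies twice on the directing effect of an ether oxygen.
- Also in its favour: the seven-membered ring exists before ring A, so no cation ever chooses between two resorcinol rings. The chosen plan pays for this with two sulfonate groups and an extra deprotection, so the alternative is better here too.
- Against it here: compound A1 must hold all five stereocentres before the step, three of them on open chains where each must be set separately. C-d is benzylic and next to the diazo ketone and may epimerise. The ethynyl ether of a para-methoxybenzylic alcohol is acid-labile. The ketene must find the alkyne across a short tether that forces a strained bicyclic cyclobutenone.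
- Comparison: on mechanism the alternative is neutral and pericyclic, the equal or the better of the acidic iodine oxidation toward the benzylic ethers. On structure the chosen plan lets each second centre follow a catalytically set first one in a ring. On step economy the alternative is more convergent, but compound A1 needs several stereocontrolled fragment syntheses and compound A2 still needs the C-a furan closed, so a lower total is not expected.

Alternative 2: The cut is the C-c=CH double bond of the dibenzocycloheptene, compound A4, traced to the keto aldehyde, compound A3, with the aldehyde on ring atom A5 and the ring B ketone on ring C. Forward, low-valent titanium from TiCl4 and zinc couples the two carbonyl groups through a titanium pinacolate and removes both oxygens (McMurry reaction); hydrogenation of compound A4 must then create C-c.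
- In its favour: the ring is closed between two carbons that are unique in the molecule, so the aryl group on C-d can be a plain dimethoxyphenyl ring. On protecting-group economy it is better than the chosen plan. Neither carbonyl group is enolisable, and the aldehyde is the same kind of intermediate as 32 (equal).
- Against it here: low-valent titanium is both reducing and Lewis acidic and threatens the two benzylic aryl ether bonds. C-c would be set by adding hydrogen to a trisubstituted triaryl alkene with no control element except the fold of the tricycle, and it is not assured that the open face is the one that leaves ring B pseudo-axial. Ring C would have to arrive at C-b already carrying a bulky ortho aroyl group.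
- Comparison: on mechanism a reductive coupling replaces a cation, which removes the competition problem but not the C-c problem; in the chosen plan the strain that threatens the hydrogenation works for the ring closure. On step economy the two are about equal: no sulfonate steps and no phosphonium salt, but a more elaborate ring C partner and a hydrogenation.

Alternative 3: The cut takes C-c out early: the CH2–ring A bond and the C-c–ring B bond of the triarylethane ester, compound A8, are made together from the vinylarene, compound A5, the aryl bromide, compound A6, and the arylzinc reagent, compound A7. Forward, with NiBr2(dme) and a chiral bis(oxazoline), the aryl group of compound A6 adds to the terminal carbon of the vinyl group of compound A5 and the benzylic nickel species couples with compound A7.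
- In its favour: C-c is set by the catalyst, independently of every other centre, which is better than the substrate control of step 20. Three simple achiral components are joined in one operation. Ring A enters as a symmetrical bis(benzyloxy)phenyl group, so closure of the seven-membered ring by the ester onto ring A has no regiochemical alternative (better). The way to the seven-membered ring is much shorter (better).
- Against it here: after compound A8 both dihydrofurans, with four stereocentres, must be built on a ring A that is already part of the seven-membered ring, with the remote C-c as the only control element. C-b must be created from a diaryl ketone, and the preferred arrangement in the folded ring is not clearly the one required. The ortho ester next to the vinyl group may slow the nickel step or lower its selectivity.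
- Comparison: the alternative sets C-c first by catalyst and leaves four centres to substrate control; the chosen plan sets the four furan centres by two catalyst-controlled conjugate additions and leaves C-c to substrate control. On mechanism both steps are of known types. On step economy the alternative wins up to the seven-membered ring and probably loses afterwards.

Key step: step 5

**Corrections to the stated design and one assumption.**
- The configurations of the flavanone (2R) and of the ring-contracted ester (2R,3R, trans) are the ones the target needs at C-e and C-d; no structure has to be corrected.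
- The C5 substituent of the flavanone is carried as CH2OPiv and not as CH3. After the key step a benzylic bromination could not be selective against the C-e and C-d hydrogens or a benzyl ether.
- The C7 oxygen is a methyl ether. A benzyl ether could not be removed by hydrogenolysis beside a benzylic pivalate; the methyl ether is cleaved by chelation in step 10.
- The resorcinol ring on C-d enters as a bis-tosylate, because of the symmetry trap described above.
- The flavanone is made by conjugate arylation of a chromone rather than by cyclisation of a chalcone, for more dependable enantioselectivity.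
- Assumption: (S)-t-BuPyOx is taken to give the (2R)-flavanone, by analogy with cyclic enones; if the sense is the opposite, the ligand enantiomers of steps 4 and 12 are exchanged.

## Route

Step 1
Reactants: 1 (3,5-dimethoxyphenyl)methanol
Product: 2 3,5-dimethoxybenzyl pivalate
Conditions: PivCl, Et3N, DMAP (cat.), CH2Cl2, 0 °C → rt
Reagents that add atoms: pivaloyl chloride CC(C)(C)C(=O)Cl
Why: Acylation of a primary alcohol; the pivalate carries the future CH2 of the seven-membered ring at the alcohol oxidation level through the acidic, oxidative and nickel-mediated steps and is removed only in step 16.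

Step 2
Reactants: 2 3,5-dimethoxybenzyl pivalate
Product: 4 2-acetyl-3-hydroxy-5-methoxybenzyl pivalate, via methoxy ketone 3 (not isolated)
Conditions: AcCl, SnCl4, CH2Cl2, −20 → 0 °C; then BCl3, −78 → 0 °C; aq. NaHCO3
Reagents that add atoms: acetyl chloride CC(=O)Cl
Why: Friedel–Crafts acylation goes para to one methoxy group and ortho to the other, next to the CH2 group (two equivalent positions; the position between the methoxy groups is less reactive, as in orcinol dimethyl ether); BCl3 then cleaves only the methyl ether that chelates to the new ketone.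

Step 3
Reactants: 4 2-acetyl-3-hydroxy-5-methoxybenzyl pivalate
Product: 6 (7-methoxy-4-oxo-4H-chromen-5-yl)methyl pivalate, via enaminone 5 (not isolated)
Conditions: Me2NCH(OMe)2, toluene, 100 °C; then aq. HCl, CH2Cl2, rt
Reagents that add atoms: N,N-dimethylformamide dimethyl acetal COC(OC)N(C)C
Why: Condensation of the acetyl group with the amide acetal gives the enaminone; acid-induced addition of the phenol and loss of dimethylamine closes the chromone (enaminone route to chromones).

Step 4
Reactants: 6 (7-methoxy-4-oxo-4H-chromen-5-yl)methyl pivalate; 7 (4-methoxyphenyl)boronic acid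
Product: 8 [(2R)-7-methoxy-2-(4-methoxyphenyl)-4-oxochroman-5-yl]methyl pivalate
Conditions: Pd(OCOCF3)2 (5 mol %), (S)-t-BuPyOx (6 mol %), NH4PF6, H2O, ClCH2CH2Cl, 60 °C
Reagents that add atoms: none
Why: Enantioselective conjugate addition of an arylboronic acid to a chromone with a cationic divalent palladium–pyridine-oxazoline catalyst; aryl transfer to C2 on the face chosen by the ligand sets C-e (R), and the palladium enolate is protonated without base, so the pyranone should not open to the chalcone.

Step 5
Reactants: 8 [(2R)-7-methoxy-2-(4-methoxyphenyl)-4-oxochroman-5-yl]methyl pivalate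
Product: 12 methyl (2R,3R)-6-methoxy-2-(4-methoxyphenyl)-4-(pivaloyloxymethyl)-2,3-dihydrobenzofuran-3-carboxylate, via enol ether 9 (not isolated), via iodane 10 (not isolated), via ortho ester 11 (not isolated)
Conditions: PhI(OAc)2 (1.2 equiv), H2SO4, HC(OMe)3, 0 °C → rt; then aq. HCl
Reagents that add atoms: trimethyl orthoformate COC(OC)OC; water O
Why: Acid and the orthoformate turn the ketone into the methyl enol ether 9, whose C3 attacks the acid-activated trivalent iodine reagent on the face opposite the C2 aryl group, and methanol adds to C4 to give the ketal iodane 10. The ipso carbon A4 then shifts from C4 to C3 from the back of the C–I bond while iodobenzene leaves (a 1,2-aryl shift through a bridged, phenonium-like transition state), and the resulting dioxocarbenium ion is taken up by methanol as ortho ester 11, which aqueous acid turns into the ester. This is the known oxidative ring contraction of flavanones to methyl 2-aryl-2,3-dihydrobenzofuran-3-carboxylates with PhI(OAc)2 or Tl(NO3)3 in trimethyl orthoformate. The five-membered ring is closed by ring contraction and not by cyclisation of a chain: the C-d–A4 bond forms as the C4–A4 bond breaks. The new centre C-d is controlled by C-e, because anti iodination followed by inversion at C3 places the ester carbon trans to the C-e aryl group, which is also the more stable epimer of this enolisable position, while C-e itself is never part of a reacting bond. The selectivity needed is migration of ring A in preference to the C2 aryl group, which would lead to an isoflavone; it is secured by the ring oxygen ortho and the methoxy group para to the migrating carbon, and by the ketal, which makes C4 a stabilised dioxocarbenium ion as ring A leaves it. Loss of configuration at C-e by opening of the pyranone should be avoided because the ketone is consumed as its enol ether under acid and no base is present.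

Step 6
Reactants: 12 methyl (2R,3R)-6-methoxy-2-(4-methoxyphenyl)-4-(pivaloyloxymethyl)-2,3-dihydrobenzofuran-3-carboxylate
Product: 13 (2R,3R)-6-methoxy-2-(4-methoxyphenyl)-4-(pivaloyloxymethyl)-2,3-dihydrobenzofuran-3-carboxylic acid
Conditions: Me3SnOH, ClCH2CH2Cl, 80 °C; then aq. HCl
Reagents that add atoms: trimethyltin hydroxide C[Sn](C)(C)O
Why: Neutral tin-assisted hydrolysis of a methyl ester; it should spare the pivalate and avoids an ester enolate, which could expel the phenoxide (retro-oxa-Michael) and scramble C-d and C-e.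

Step 7
Reactants: 14 1-iodo-3,5-dimethoxybenzene
Product: 15 5-iodobenzene-1,3-diol
Conditions: BBr3, CH2Cl2, −78 °C → rt; H2O
Reagents that add atoms: none
Why: Lewis-acid cleavage of aryl methyl ethers on a simple arene.

Step 8
Reactants: 15 5-iodobenzene-1,3-diol
Product: 16 5-iodo-1,3-phenylene bis(4-methylbenzenesulfonate)
Conditions: TsCl, Et3N, DMAP (cat.), CH2Cl2, 0 °C → rt
Reagents that add atoms: 4-methylbenzenesulfonyl chloride Cc1ccc(S(=O)(=O)Cl)cc1
Why: Sulfonylation of both phenols; the tosylates make this ring non-nucleophilic, so that it can neither be acylated in step 10, attacked by the iodine oxidant in step 13, nor capture the C-c cation in step 20, and aryl tosylates are inert to nickel–bipyridine catalysis at room temperature.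

Step 9
Reactants: 13 (2R,3R)-6-methoxy-2-(4-methoxyphenyl)-4-(pivaloyloxymethyl)-2,3-dihydrobenzofuran-3-carboxylic acid; 16 5-iodo-1,3-phenylene bis(4-methylbenzenesulfonate)
Product: 18 [(2R,3R)-3-[3,5-bis(tosyloxy)phenyl]-6-methoxy-2-(4-methoxyphenyl)-2,3-dihydrobenzofuran-4-yl]methyl pivalate, via redox-active ester 17 (not isolated)
Conditions: N-hydroxyphthalimide, i-PrN=C=N-i-Pr, DMAP (cat.), CH2Cl2, rt; then 16, NiBr2(dme) (10 mol %), 4,4′-di-tert-butyl-2,2′-bipyridine, Zn, DMA, rt
Reagents that add atoms: none
Why: Nickel-catalysed decarboxylative cross-electrophile coupling of an N-hydroxyphthalimide ester with an aryl iodide; one-electron reduction of the ester releases CO2 and the benzylic radical at C-d, which the aryl–nickel species should capture on the face away from the C-e aryl group, so the aryl group enters trans (C-d R) and C-e is untouched.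

Step 10
Reactants: 18 [(2R,3R)-3-[3,5-bis(tosyloxy)phenyl]-6-methoxy-2-(4-methoxyphenyl)-2,3-dihydrobenzofuran-4-yl]methyl pivalate
Product: 20 [(2R,3R)-5-acetyl-3-[3,5-bis(tosyloxy)phenyl]-6-hydroxy-2-(4-methoxyphenyl)-2,3-dihydrobenzofuran-4-yl]methyl pivalate, via methoxy ketone 19 (not isolated)
Conditions: AcCl, SnCl4, CH2Cl2, −40 → −10 °C; then BCl3 (1.2 equiv), −78 → 0 °C; aq. NaHCO3
Reagents that add atoms: acetyl chloride CC(=O)Cl
Why: Friedel–Crafts acylation of ring A at A6, the only free position para to an ether oxygen (the furan oxygen on A3) and the same kind of position as in step 2, while the other rings are an anisole and the deactivated bis-tosylate; BCl3 then removes the A1 methyl group through the chelate with the new ketone and frees the phenol for the second pyranone.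

Step 11
Reactants: 20 [(2R,3R)-5-acetyl-3-[3,5-bis(tosyloxy)phenyl]-6-hydroxy-2-(4-methoxyphenyl)-2,3-dihydrobenzofuran-4-yl]methyl pivalate
Product: 22 [(2R,3R)-3-[3,5-bis(tosyloxy)phenyl]-2-(4-methoxyphenyl)-5-oxo-2,3-dihydro-5H-furo[3,2-g]chromen-4-yl]methyl pivalate, via enaminone 21 (not isolated)
Conditions: Me2NCH(OMe)2, toluene, 100 °C; then aq. HCl, CH2Cl2, rt
Reagents that add atoms: N,N-dimethylformamide dimethyl acetal COC(OC)N(C)C
Why: The same enaminone route to the chromone as in step 3, now on the A1 phenol and the A6 acetyl group.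

Step 12
Reactants: 22 [(2R,3R)-3-[3,5-bis(tosyloxy)phenyl]-2-(4-methoxyphenyl)-5-oxo-2,3-dihydro-5H-furo[3,2-g]chromen-4-yl]methyl pivalate; 7 (4-methoxyphenyl)boronic acid
Product: 23 [(2R,3R,7S)-3-[3,5-bis(tosyloxy)phenyl]-2,7-bis(4-methoxyphenyl)-5-oxo-2,3,6,7-tetrahydro-5H-furo[3,2-g]chromen-4-yl]methyl pivalate
Conditions: Pd(OCOCF3)2 (5 mol %), (R)-t-BuPyOx (6 mol %), NH4PF6, H2O, ClCH2CH2Cl, 60 °C
Reagents that add atoms: none
Why: The conjugate arylation of step 4 with the enantiomeric ligand; catalyst control sets C-a (S), the mirror image of C-e, and the existing centres lie far from the reacting carbon and should not interfere.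

Step 13
Reactants: 23 [(2R,3R,7S)-3-[3,5-bis(tosyloxy)phenyl]-2,7-bis(4-methoxyphenyl)-5-oxo-2,3,6,7-tetrahydro-5H-furo[3,2-g]chromen-4-yl]methyl pivalate
Product: 27 methyl (2R,3R,5S,6S)-3-[3,5-bis(tosyloxy)phenyl]-2,6-bis(4-methoxyphenyl)-4-(pivaloyloxymethyl)-2,3,5,6-tetrahydrobenzo[1,2-b:5,4-b']difuran-5-carboxylate, via enol ether 24 (not isolated), via iodane 25 (not isolated), via ortho ester 26 (not isolated)
Conditions: PhI(OAc)2 (1.2 equiv), H2SO4, HC(OMe)3, 0 °C → rt; then aq. HCl
Reagents that add atoms: trimethyl orthoformate COC(OC)OC; water O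
Why: Second use of the oxidative ring contraction of step 5: ring carbon A6, with oxygen ortho (on A1) and para (on A3), migrates from the carbonyl carbon to C3 and forms A6–C-b, and the ester settles trans to the C-a aryl group (C-b S); the bis-tosylate ring and the anisole rings are too electron-poor to react with the oxidant.

Step 14
Reactants: 27 methyl (2R,3R,5S,6S)-3-[3,5-bis(tosyloxy)phenyl]-2,6-bis(4-methoxyphenyl)-4-(pivaloyloxymethyl)-2,3,5,6-tetrahydrobenzo[1,2-b:5,4-b']difuran-5-carboxylate
Product: 28 (2R,3R,5S,6S)-3-[3,5-bis(tosyloxy)phenyl]-2,6-bis(4-methoxyphenyl)-4-(pivaloyloxymethyl)-2,3,5,6-tetrahydrobenzo[1,2-b:5,4-b']difuran-5-carboxylic acid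
Conditions: Me3SnOH, ClCH2CH2Cl, 80 °C; then aq. HCl
Reagents that add atoms: trimethyltin hydroxide C[Sn](C)(C)O
Why: The neutral methyl ester hydrolysis of step 6; pivalate and aryl tosylates should be spared and no enolate is formed.

Step 15
Reactants: 28 (2R,3R,5S,6S)-3-[3,5-bis(tosyloxy)phenyl]-2,6-bis(4-methoxyphenyl)-4-(pivaloyloxymethyl)-2,3,5,6-tetrahydrobenzo[1,2-b:5,4-b']difuran-5-carboxylic acid; 14 1-iodo-3,5-dimethoxybenzene
Product: 30 [(2R,3R,5S,6S)-3-[3,5-bis(tosyloxy)phenyl]-5-(3,5-dimethoxyphenyl)-2,6-bis(4-methoxyphenyl)-2,3,5,6-tetrahydrobenzo[1,2-b:5,4-b']difuran-4-yl]methyl pivalate, via redox-active ester 29 (not isolated)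
Conditions: N-hydroxyphthalimide, i-PrN=C=N-i-Pr, DMAP (cat.), CH2Cl2, rt; then 14, NiBr2(dme) (10 mol %), 4,4′-di-tert-butyl-2,2′-bipyridine, Zn, DMA, rt
Reagents that add atoms: none
Why: The decarboxylative arylation of step 9; ring C should enter trans to the C-a aryl group (C-b S), the aryl tosylates do not add to zerovalent nickel under these conditions, and the two resorcinol rings are now chemically different.

Step 16
Reactants: 30 [(2R,3R,5S,6S)-3-[3,5-bis(tosyloxy)phenyl]-5-(3,5-dimethoxyphenyl)-2,6-bis(4-methoxyphenyl)-2,3,5,6-tetrahydrobenzo[1,2-b:5,4-b']difuran-4-yl]methyl pivalate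
Product: 31 [(2R,3R,5S,6S)-3-[3,5-bis(tosyloxy)phenyl]-5-(3,5-dimethoxyphenyl)-2,6-bis(4-methoxyphenyl)-2,3,5,6-tetrahydrobenzo[1,2-b:5,4-b']difuran-4-yl]methanol
Conditions: i-Bu2AlH, CH2Cl2, −78 °C; aq. potassium sodium tartrate (KNaC4H4O6)
Reagents that add atoms: none
Why: Reductive cleavage of the pivalate; aryl tosylates and aryl ethers are inert to the hydride at low temperature.

Step 17
Reactants: 31 [(2R,3R,5S,6S)-3-[3,5-bis(tosyloxy)phenyl]-5-(3,5-dimethoxyphenyl)-2,6-bis(4-methoxyphenyl)-2,3,5,6-tetrahydrobenzo[1,2-b:5,4-b']difuran-4-yl]methanol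
Product: 32 (2R,3R,5S,6S)-3-[3,5-bis(tosyloxy)phenyl]-5-(3,5-dimethoxyphenyl)-2,6-bis(4-methoxyphenyl)-2,3,5,6-tetrahydrobenzo[1,2-b:5,4-b']difuran-4-carbaldehyde
Conditions: Dess–Martin periodinane, NaHCO3, CH2Cl2, rt
Reagents that add atoms: none
Why: Dess–Martin oxidation of a primary benzylic alcohol to the aldehyde under buffered neutral conditions.

Step 18
Reactants: 33 (2,4-dimethoxyphenyl)methanol
Product: 34 (2,4-dimethoxybenzyl)triphenylphosphonium bromide
Conditions: Ph3P·HBr, MeCN, 80 °C
Reagents that add atoms: triphenylphosphine hydrobromide Br.c1ccc(P(c2ccccc2)c2ccccc2)cc1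
Why: The electron-rich benzylic alcohol ionises under HBr and the cation is trapped by triphenylphosphine, a standard preparation of benzylphosphonium salts.

Step 19
Reactants: 32 (2R,3R,5S,6S)-3-[3,5-bis(tosyloxy)phenyl]-5-(3,5-dimethoxyphenyl)-2,6-bis(4-methoxyphenyl)-2,3,5,6-tetrahydrobenzo[1,2-b:5,4-b']difuran-4-carbaldehyde; 34 (2,4-dimethoxybenzyl)triphenylphosphonium bromide
Product: 36 5-[(2R,3R,5S,6S)-4-[2-(2,4-dimethoxyphenyl)ethenyl]-5-(3,5-dimethoxyphenyl)-2,6-bis(4-methoxyphenyl)-2,3,5,6-tetrahydrobenzo[1,2-b:5,4-b']difuran-3-yl]-1,3-phenylene bis(4-methylbenzenesulfonate) (E/Z mixture), via ylide 35 (not isolated)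
Conditions: 34, KOt-Bu, THF, 0 °C; then 32, 0 °C → rt
Reagents that add atoms: none
Why: Wittig olefination with a semi-stabilised ylide; the E/Z mixture is used as such, because both isomers give the same cation in step 20.

Step 20
Reactants: 36 5-[(2R,3R,5S,6S)-4-[2-(2,4-dimethoxyphenyl)ethenyl]-5-(3,5-dimethoxyphenyl)-2,6-bis(4-methoxyphenyl)-2,3,5,6-tetrahydrobenzo[1,2-b:5,4-b']difuran-3-yl]-1,3-phenylene bis(4-methylbenzenesulfonate) (E/Z mixture)
Product: 37 hexamethyl ether bis-tosylate of the target (C-a S; C-b S; C-c S; C-d R; C-e R)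
Conditions: CF3CO2H, CH2Cl2, −20 → 0 °C
Reagents that add atoms: none
Why: Intramolecular Friedel–Crafts alkylation: the stilbene is protonated at the carbon next to ring A, giving the C-c cation stabilised by the 2,4-dimethoxyphenyl ring, and the ortho carbon of ring C closes the seven-membered ring, the closure that takes ε-viniferin to the ampelopsin B skeleton under acid. Ring B should turn away from the methoxy group ortho to the attacking carbon (allylic 1,3-strain) and end on the face of the C-b hydrogen, which is the (S) configuration at C-c. The tosylated ring on C-d is too electron-poor to compete.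

Step 21
Reactants: 37 hexamethyl ether bis-tosylate of the target (C-a S; C-b S; C-c S; C-d R; C-e R)
Product: 38 hexamethyl ether of the target with the free 3,5-dihydroxyphenyl group on C-d
Conditions: KOH, MeOH/THF, 60 °C; then aq. HCl
Reagents that add atoms: none
Why: Hydroxide attacks sulfur of the aryl sulfonates and releases the two phenols; no other phenol is present and the dihydrofurans have no acidic position, so hot base should be tolerated.

Step 22
Reactants: 38 hexamethyl ether of the target with the free 3,5-dihydroxyphenyl group on C-d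
Product: 39 target CNP0154047.3 (C-a S; C-b S; C-c S; C-d R; C-e R)
Conditions: BBr3 (excess), CH2Cl2, −78 °C → rt; MeOH, then H2O
Reagents that add atoms: none
Why: Lewis-acid cleavage of the six aryl methyl ethers; a benzylic aryl ether that ionises should re-close to the trans dihydrofuran, because C-b and C-d are not affected and anchor the configuration.

## Compound list

1 | (3,5-dimethoxyphenyl)methanol | COc1cc(CO)cc(OC)c1 | starting material
2 | 3,5-dimethoxybenzyl pivalate | COc1cc(COC(=O)C(C)(C)C)cc(OC)c1 | intermediate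
3 | 2-acetyl-3,5-dimethoxybenzyl pivalate | COc1cc(OC)c(C(C)=O)c(COC(=O)C(C)(C)C)c1 | intermediate (not isolated)
4 | 2-acetyl-3-hydroxy-5-methoxybenzyl pivalate | COc1cc(O)c(C(C)=O)c(COC(=O)C(C)(C)C)c1 | intermediate
5 | 2-[(E)-3-(dimethylamino)prop-2-enoyl]-3-hydroxy-5-methoxybenzyl pivalate | COc1cc(O)c(C(=O)/C=C/N(C)C)c(COC(=O)C(C)(C)C)c1 | intermediate (not isolated)
6 | (7-methoxy-4-oxo-4H-chromen-5-yl)methyl pivalate | COc1cc2occc(=O)c2c(COC(=O)C(C)(C)C)c1 | intermediate
7 | (4-methoxyphenyl)boronic acid | COc1ccc(B(O)O)cc1 | starting material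
8 | [(2R)-7-methoxy-2-(4-methoxyphenyl)-4-oxochroman-5-yl]methyl pivalate | COc1cc2c(c(COC(=O)C(C)(C)C)c1)C(=O)C[C@H](c1ccc(OC)cc1)O2 | intermediate
9 | [(2R)-4,7-dimethoxy-2-(4-methoxyphenyl)-2H-chromen-5-yl]methyl pivalate | COc1cc2c(c(COC(=O)C(C)(C)C)c1)C(OC)=C[C@H](c1ccc(OC)cc1)O2 | intermediate (not isolated)
10 | [(2S,3S)-3-[acetoxy(phenyl)-λ3-iodanyl]-4,4,7-trimethoxy-2-(4-methoxyphenyl)chroman-5-yl]methyl pivalate (iodine trans to the C2 aryl group) | COc1cc2c(c(COC(=O)C(C)(C)C)c1)C(OC)(OC)[C@@H](I(OC(C)=O)c1ccccc1)[C@H](c1ccc(OC)cc1)O2 | intermediate (not isolated)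
11 | [(2R,3R)-6-methoxy-2-(4-methoxyphenyl)-3-(trimethoxymethyl)-2,3-dihydrobenzofuran-4-yl]methyl pivalate | COc1cc2c(c(COC(=O)C(C)(C)C)c1)[C@@H](C(OC)(OC)OC)[C@H](c1ccc(OC)cc1)O2 | intermediate (not isolated)
12 | methyl (2R,3R)-6-methoxy-2-(4-methoxyphenyl)-4-(pivaloyloxymethyl)-2,3-dihydrobenzofuran-3-carboxylate | COc1cc2c(c(COC(=O)C(C)(C)C)c1)[C@@H](C(=O)OC)[C@H](c1ccc(OC)cc1)O2 | intermediate
13 | (2R,3R)-6-methoxy-2-(4-methoxyphenyl)-4-(pivaloyloxymethyl)-2,3-dihydrobenzofuran-3-carboxylic acid | COc1cc2c(c(COC(=O)C(C)(C)C)c1)[C@@H](C(=O)O)[C@H](c1ccc(OC)cc1)O2 | intermediate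
14 | 1-iodo-3,5-dimethoxybenzene | COc1cc(I)cc(OC)c1 | starting material
15 | 5-iodobenzene-1,3-diol | Oc1cc(O)cc(I)c1 | intermediate
16 | 5-iodo-1,3-phenylene bis(4-methylbenzenesulfonate) | Cc1ccc(S(=O)(=O)Oc2cc(I)cc(OS(=O)(=O)c3ccc(C)cc3)c2)cc1 | intermediate
17 | 1,3-dioxoisoindolin-2-yl (2R,3R)-6-methoxy-2-(4-methoxyphenyl)-4-(pivaloyloxymethyl)-2,3-dihydrobenzofuran-3-carboxylate | COc1cc2c(c(COC(=O)C(C)(C)C)c1)[C@@H](C(=O)ON1C(=O)c3ccccc3C1=O)[C@H](c1ccc(OC)cc1)O2 | intermediate (not isolated)
18 | [(2R,3R)-3-[3,5-bis(tosyloxy)phenyl]-6-methoxy-2-(4-methoxyphenyl)-2,3-dihydrobenzofuran-4-yl]methyl pivalate | COc1cc2c(c(COC(=O)C(C)(C)C)c1)[C@@H](c1cc(OS(=O)(=O)c3ccc(C)cc3)cc(OS(=O)(=O)c3ccc(C)cc3)c1)[C@H](c1ccc(OC)cc1)O2 | intermediate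
19 | [(2R,3R)-5-acetyl-3-[3,5-bis(tosyloxy)phenyl]-6-methoxy-2-(4-methoxyphenyl)-2,3-dihydrobenzofuran-4-yl]methyl pivalate | CC(=O)c1c(OC)cc2c(c1COC(=O)C(C)(C)C)[C@@H](c1cc(OS(=O)(=O)c3ccc(C)cc3)cc(OS(=O)(=O)c3ccc(C)cc3)c1)[C@H](c1ccc(OC)cc1)O2 | intermediate (not isolated)
20 | [(2R,3R)-5-acetyl-3-[3,5-bis(tosyloxy)phenyl]-6-hydroxy-2-(4-methoxyphenyl)-2,3-dihydrobenzofuran-4-yl]methyl pivalate | CC(=O)c1c(O)cc2c(c1COC(=O)C(C)(C)C)[C@@H](c1cc(OS(=O)(=O)c3ccc(C)cc3)cc(OS(=O)(=O)c3ccc(C)cc3)c1)[C@H](c1ccc(OC)cc1)O2 | intermediate
21 | [(2R,3R)-3-[3,5-bis(tosyloxy)phenyl]-5-[(E)-3-(dimethylamino)prop-2-enoyl]-6-hydroxy-2-(4-methoxyphenyl)-2,3-dihydrobenzofuran-4-yl]methyl pivalate | CN(C)/C=C/C(=O)c1c(O)cc2c(c1COC(=O)C(C)(C)C)[C@@H](c1cc(OS(=O)(=O)c3ccc(C)cc3)cc(OS(=O)(=O)c3ccc(C)cc3)c1)[C@H](c1ccc(OC)cc1)O2 | intermediate (not isolated)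
22 | [(2R,3R)-3-[3,5-bis(tosyloxy)phenyl]-2-(4-methoxyphenyl)-5-oxo-2,3-dihydro-5H-furo[3,2-g]chromen-4-yl]methyl pivalate | O=c1ccoc2cc3c(c(COC(=O)C(C)(C)C)c12)[C@@H](c1cc(OS(=O)(=O)c4ccc(C)cc4)cc(OS(=O)(=O)c4ccc(C)cc4)c1)[C@H](c1ccc(OC)cc1)O3 | intermediate
23 | [(2R,3R,7S)-3-[3,5-bis(tosyloxy)phenyl]-2,7-bis(4-methoxyphenyl)-5-oxo-2,3,6,7-tetrahydro-5H-furo[3,2-g]chromen-4-yl]methyl pivalate | O=C1C[C@@H](c2ccc(OC)cc2)Oc2cc3c(c(COC(=O)C(C)(C)C)c21)[C@@H](c1cc(OS(=O)(=O)c4ccc(C)cc4)cc(OS(=O)(=O)c4ccc(C)cc4)c1)[C@H](c1ccc(OC)cc1)O3 | intermediate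
24 | [(2R,3R,7S)-3-[3,5-bis(tosyloxy)phenyl]-5-methoxy-2,7-bis(4-methoxyphenyl)-2,3-dihydro-7H-furo[3,2-g]chromen-4-yl]methyl pivalate | COC1=C[C@@H](c2ccc(OC)cc2)Oc2cc3c(c(COC(=O)C(C)(C)C)c21)[C@@H](c1cc(OS(=O)(=O)c4ccc(C)cc4)cc(OS(=O)(=O)c4ccc(C)cc4)c1)[C@H](c1ccc(OC)cc1)O3 | intermediate (not isolated)
25 | [(2R,3R,6R,7R)-6-[acetoxy(phenyl)-λ3-iodanyl]-3-[3,5-bis(tosyloxy)phenyl]-5,5-dimethoxy-2,7-bis(4-methoxyphenyl)-2,3,6,7-tetrahydro-5H-furo[3,2-g]chromen-4-yl]methyl pivalate (iodine trans to the C7 aryl group) | COC1(OC)[C@H](I(OC(C)=O)c2ccccc2)[C@@H](c2ccc(OC)cc2)Oc2cc3c(c(COC(=O)C(C)(C)C)c21)[C@@H](c1cc(OS(=O)(=O)c4ccc(C)cc4)cc(OS(=O)(=O)c4ccc(C)cc4)c1)[C@H](c1ccc(OC)cc1)O3 | intermediate (not isolated)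
26 | [(2R,3R,5S,6S)-3-[3,5-bis(tosyloxy)phenyl]-2,6-bis(4-methoxyphenyl)-5-(trimethoxymethyl)-2,3,5,6-tetrahydrobenzo[1,2-b:5,4-b']difuran-4-yl]methyl pivalate | COc1ccc([C@H]2Oc3cc4c(c(COC(=O)C(C)(C)C)c3[C@@H]2C(OC)(OC)OC)[C@@H](c2cc(OS(=O)(=O)c5ccc(C)cc5)cc(OS(=O)(=O)c5ccc(C)cc5)c2)[C@H](c2ccc(OC)cc2)O4)cc1 | intermediate (not isolated)
27 | methyl (2R,3R,5S,6S)-3-[3,5-bis(tosyloxy)phenyl]-2,6-bis(4-methoxyphenyl)-4-(pivaloyloxymethyl)-2,3,5,6-tetrahydrobenzo[1,2-b:5,4-b']difuran-5-carboxylate | COc1ccc([C@H]2Oc3cc4c(c(COC(=O)C(C)(C)C)c3[C@@H]2C(=O)OC)[C@@H](c2cc(OS(=O)(=O)c5ccc(C)cc5)cc(OS(=O)(=O)c5ccc(C)cc5)c2)[C@H](c2ccc(OC)cc2)O4)cc1 | intermediate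
28 | (2R,3R,5S,6S)-3-[3,5-bis(tosyloxy)phenyl]-2,6-bis(4-methoxyphenyl)-4-(pivaloyloxymethyl)-2,3,5,6-tetrahydrobenzo[1,2-b:5,4-b']difuran-5-carboxylic acid | COc1ccc([C@H]2Oc3cc4c(c(COC(=O)C(C)(C)C)c3[C@@H]2C(=O)O)[C@@H](c2cc(OS(=O)(=O)c5ccc(C)cc5)cc(OS(=O)(=O)c5ccc(C)cc5)c2)[C@H](c2ccc(OC)cc2)O4)cc1 | intermediate
29 | 1,3-dioxoisoindolin-2-yl (2R,3R,5S,6S)-3-[3,5-bis(tosyloxy)phenyl]-2,6-bis(4-methoxyphenyl)-4-(pivaloyloxymethyl)-2,3,5,6-tetrahydrobenzo[1,2-b:5,4-b']difuran-5-carboxylate | COc1ccc([C@H]2Oc3cc4c(c(COC(=O)C(C)(C)C)c3[C@@H]2C(=O)ON2C(=O)c5ccccc5C2=O)[C@@H](c2cc(OS(=O)(=O)c5ccc(C)cc5)cc(OS(=O)(=O)c5ccc(C)cc5)c2)[C@H](c2ccc(OC)cc2)O4)cc1 | intermediate (not isolated)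
30 | [(2R,3R,5S,6S)-3-[3,5-bis(tosyloxy)phenyl]-5-(3,5-dimethoxyphenyl)-2,6-bis(4-methoxyphenyl)-2,3,5,6-tetrahydrobenzo[1,2-b:5,4-b']difuran-4-yl]methyl pivalate | COc1ccc([C@H]2Oc3cc4c(c(COC(=O)C(C)(C)C)c3[C@@H]2c2cc(OC)cc(OC)c2)[C@@H](c2cc(OS(=O)(=O)c5ccc(C)cc5)cc(OS(=O)(=O)c5ccc(C)cc5)c2)[C@H](c2ccc(OC)cc2)O4)cc1 | intermediate
31 | [(2R,3R,5S,6S)-3-[3,5-bis(tosyloxy)phenyl]-5-(3,5-dimethoxyphenyl)-2,6-bis(4-methoxyphenyl)-2,3,5,6-tetrahydrobenzo[1,2-b:5,4-b']difuran-4-yl]methanol | COc1ccc([C@H]2Oc3cc4c(c(CO)c3[C@@H]2c2cc(OC)cc(OC)c2)[C@@H](c2cc(OS(=O)(=O)c5ccc(C)cc5)cc(OS(=O)(=O)c5ccc(C)cc5)c2)[C@H](c2ccc(OC)cc2)O4)cc1 | intermediate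
32 | (2R,3R,5S,6S)-3-[3,5-bis(tosyloxy)phenyl]-5-(3,5-dimethoxyphenyl)-2,6-bis(4-methoxyphenyl)-2,3,5,6-tetrahydrobenzo[1,2-b:5,4-b']difuran-4-carbaldehyde | COc1ccc([C@H]2Oc3cc4c(c(C=O)c3[C@@H]2c2cc(OC)cc(OC)c2)[C@@H](c2cc(OS(=O)(=O)c5ccc(C)cc5)cc(OS(=O)(=O)c5ccc(C)cc5)c2)[C@H](c2ccc(OC)cc2)O4)cc1 | intermediate
33 | (2,4-dimethoxyphenyl)methanol | COc1ccc(CO)c(OC)c1 | starting material
34 | (2,4-dimethoxybenzyl)triphenylphosphonium bromide | COc1ccc(C[P+](c2ccccc2)(c2ccccc2)c2ccccc2)c(OC)c1.[Br-] | intermediate
35 | (2,4-dimethoxybenzylidene)triphenylphosphorane | COc1ccc(C=P(c2ccccc2)(c2ccccc2)c2ccccc2)c(OC)c1 | intermediate (not isolated)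
36 | 5-[(2R,3R,5S,6S)-4-[2-(2,4-dimethoxyphenyl)ethenyl]-5-(3,5-dimethoxyphenyl)-2,6-bis(4-methoxyphenyl)-2,3,5,6-tetrahydrobenzo[1,2-b:5,4-b']difuran-3-yl]-1,3-phenylene bis(4-methylbenzenesulfonate), E/Z mixture | COc1ccc([C@H]2Oc3cc4c(c(C=Cc5ccc(OC)cc5OC)c3[C@@H]2c2cc(OC)cc(OC)c2)[C@@H](c2cc(OS(=O)(=O)c5ccc(C)cc5)cc(OS(=O)(=O)c5ccc(C)cc5)c2)[C@H](c2ccc(OC)cc2)O4)cc1 | intermediate
37 | hexamethyl ether bis-tosylate of the target: the hexacycle with OMe on both 4-oxyphenyl rings, on ring C and on ring B, and OTs on both oxygens of the C-d aryl ring (C-a S; C-b S; C-c S; C-d R; C-e R) | COc1ccc([C@H]2Oc3cc4c(c5c3[C@@H]2c2cc(OC)cc(OC)c2[C@H](c2ccc(OC)cc2OC)C5)[C@@H](c2cc(OS(=O)(=O)c6ccc(C)cc6)cc(OS(=O)(=O)c6ccc(C)cc6)c2)[C@H](c2ccc(OC)cc2)O4)cc1 | intermediate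
38 | hexamethyl ether of the target with the free 3,5-dihydroxyphenyl group on C-d (C-a S; C-b S; C-c S; C-d R; C-e R) | COc1ccc([C@H]2Oc3cc4c(c5c3[C@@H]2c2cc(OC)cc(OC)c2[C@H](c2ccc(OC)cc2OC)C5)[C@@H](c2cc(O)cc(O)c2)[C@H](c2ccc(OC)cc2)O4)cc1 | intermediate
39 | CNP0154047.3 (C-a S; C-b S; C-c S; C-d R; C-e R) | Oc1ccc([C@H]2Oc3cc4c(c5c3[C@@H]2c2cc(O)cc(O)c2[C@H](c2ccc(O)cc2O)C5)[C@@H](c2cc(O)cc(O)c2)[C@H](c2ccc(O)cc2)O4)cc1 | target

## Step count and risks

Total: 22 steps. Longest linear sequence: 19 steps (steps 1–6, 9–17 and 19–22).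

**Step 5 (key step; the same applies to step 13).** The most likely failures are migration of the C2 aryl group instead of ring A (isoflavone formation), slow enol ether formation next to the peri CH2OPiv group, and erosion of the C-e configuration by acid-induced opening and re-closure of the pyranone before iodination. The fallback sets out from 8 and returns at 12, and contracts the ring by a carbene shift in which only ring A can migrate. Deprotonation with LiN(SiMe3)2 at −78 °C and acylation with CF3CO2CH2CF3 would give the trifluoroacetyl ketone F1. Diazo transfer with 4-acetamidobenzenesulfonyl azide and Et3N would give the 3-diazo flavanone F2. Irradiation in methanol (Wolff rearrangement) would move A4 to C3 and give the ketene F3, which takes up methanol and should settle as the trans ester 12.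

**Step 9 (and step 15).** The most likely failures are dimerisation or reduction of the benzylic radical before it meets nickel, and poor facial selectivity in its capture, which cannot be corrected afterwards. The fallback sets out from 13, passes through 17 and returns at 18, and replaces radical capture at nickel by a boronate coupling. Decarboxylative borylation of 17 (B2pin2, Cu(acac)2, LiOH·H2O, MgCl2) would give the trans pinacol boronate F4. Suzuki–Miyaura coupling of this secondary benzylic boronate with 16 (Pd2(dba)3, PPh3, Ag2O) would give 18 with retention. For step 15 the same two operations would be used with 14.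

**Step 10.** The most likely failures are opening of the existing dihydrofuran at its benzylic aryl ether by the stoichiometric Lewis acid, and substitution at A2 instead of A6. The fallback sets out from 18 and returns at 19, and makes the A6–carbon bond without a Lewis acid. Bromination with N-bromosuccinimide in MeCN would give the A6 bromide F5, whose regiochemistry can be checked before going on. Coupling with tributyl(1-ethoxyvinyl)stannane and Pd(PPh3)4 (Kosugi–Migita–Stille) would give the enol ether F6. Dilute aqueous HCl would give 19, which is then taken to 20 with BCl3 alone.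

**Step 20.** The most likely failures are poor facial selectivity at C-c in the ring closure, and opening of the benzylic aryl ethers or oligomerisation under the Brønsted acid. The fallback sets out from 32 and returns at 37, and generates the same cation by ionisation of an alcohol under a catalytic Lewis acid at low temperature, so that no strong protic acid is present. Wittig reaction of 32 with the ylide from MeOCH2PPh3Cl and KOt-Bu would give the methyl enol ether F7. Mild aqueous acid would give the homologous aldehyde F8. (2,4-Dimethoxyphenyl)magnesium bromide would give the secondary alcohol F9 (either epimer). Bi(OTf)3 (5 mol %) in CH2Cl2 at −20 °C would ionise it and close the ring to 37.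

**Step 22.** The most likely failure is irreversible cleavage of the benzylic aryl ether bonds by the boron Lewis acid, with capture of the cations by bromide instead of re-closure, together with incomplete demethylation. The fallback sets out from 38 and returns at 39, and removes the methyl groups by nucleophilic attack at carbon under basic conditions (NaSEt, DMF, 140 °C, under argon), which the benzylic ethers should tolerate. It makes no new compound (F0).

## Further compounds

F1 | step 5 | [(2R)-7-methoxy-2-(4-methoxyphenyl)-4-oxo-3-(trifluoroacetyl)chroman-5-yl]methyl pivalate (C3 epimers and enol) | COc1cc2c(c(COC(=O)C(C)(C)C)c1)C(=O)C(C(=O)C(F)(F)F)[C@H](c1ccc(OC)cc1)O2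
F2 | step 5 | [(2S)-3-diazo-7-methoxy-2-(4-methoxyphenyl)-4-oxochroman-5-yl]methyl pivalate (C2 arranged as in 8) | COc1cc2c(c(COC(=O)C(C)(C)C)c1)C(=O)C(=[N+]=[N-])[C@H](c1ccc(OC)cc1)O2
F3 | step 5 | [6-methoxy-2-(4-methoxyphenyl)-3-(oxomethylidene)-2,3-dihydrobenzofuran-4-yl]methyl pivalate (ketene; C2 arranged as in 8) | COc1cc2c(c(COC(=O)C(C)(C)C)c1)C(=C=O)[C@H](c1ccc(OC)cc1)O2
F4 | step 9 | [(2R,3R)-6-methoxy-2-(4-methoxyphenyl)-3-(4,4,5,5-tetramethyl-1,3,2-dioxaborolan-2-yl)-2,3-dihydrobenzofuran-4-yl]methyl pivalate (trans) | COc1cc2c(c(COC(=O)C(C)(C)C)c1)[C@@H](B1OC(C)(C)C(C)(C)O1)[C@H](c1ccc(OC)cc1)O2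
F5 | step 10 | [(2R,3R)-5-bromo-3-[3,5-bis(tosyloxy)phenyl]-6-methoxy-2-(4-methoxyphenyl)-2,3-dihydrobenzofuran-4-yl]methyl pivalate | COc1cc2c(c(COC(=O)C(C)(C)C)c1Br)[C@@H](c1cc(OS(=O)(=O)c3ccc(C)cc3)cc(OS(=O)(=O)c3ccc(C)cc3)c1)[C@H](c1ccc(OC)cc1)O2
F6 | step 10 | [(2R,3R)-3-[3,5-bis(tosyloxy)phenyl]-5-(1-ethoxyethenyl)-6-methoxy-2-(4-methoxyphenyl)-2,3-dihydrobenzofuran-4-yl]methyl pivalate | CCOC(=C)c1c(OC)cc2c(c1COC(=O)C(C)(C)C)[C@@H](c1cc(OS(=O)(=O)c3ccc(C)cc3)cc(OS(=O)(=O)c3ccc(C)cc3)c1)[C@H](c1ccc(OC)cc1)O2
F7 | step 20 | 5-[(2R,3R,5S,6S)-5-(3,5-dimethoxyphenyl)-4-(2-methoxyethenyl)-2,6-bis(4-methoxyphenyl)-2,3,5,6-tetrahydrobenzo[1,2-b:5,4-b']difuran-3-yl]-1,3-phenylene bis(4-methylbenzenesulfonate) (E/Z mixture) | COc1ccc([C@H]2Oc3cc4c(c(C=COC)c3[C@@H]2c2cc(OC)cc(OC)c2)[C@@H](c2cc(OS(=O)(=O)c5ccc(C)cc5)cc(OS(=O)(=O)c5ccc(C)cc5)c2)[C@H](c2ccc(OC)cc2)O4)cc1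
F8 | step 20 | 5-[(2R,3R,5S,6S)-5-(3,5-dimethoxyphenyl)-2,6-bis(4-methoxyphenyl)-4-(2-oxoethyl)-2,3,5,6-tetrahydrobenzo[1,2-b:5,4-b']difuran-3-yl]-1,3-phenylene bis(4-methylbenzenesulfonate) | COc1ccc([C@H]2Oc3cc4c(c(CC=O)c3[C@@H]2c2cc(OC)cc(OC)c2)[C@@H](c2cc(OS(=O)(=O)c5ccc(C)cc5)cc(OS(=O)(=O)c5ccc(C)cc5)c2)[C@H](c2ccc(OC)cc2)O4)cc1
F9 | step 20 | 5-[(2R,3R,5S,6S)-4-[2-(2,4-dimethoxyphenyl)-2-hydroxyethyl]-5-(3,5-dimethoxyphenyl)-2,6-bis(4-methoxyphenyl)-2,3,5,6-tetrahydrobenzo[1,2-b:5,4-b']difuran-3-yl]-1,3-phenylene bis(4-methylbenzenesulfonate) (both carbinol epimers) | COc1ccc([C@H]2Oc3cc4c(c(CC(O)c5ccc(OC)cc5OC)c3[C@@H]2c2cc(OC)cc(OC)c2)[C@@H](c2cc(OS(=O)(=O)c5ccc(C)cc5)cc(OS(=O)(=O)c5ccc(C)cc5)c2)[C@H](c2ccc(OC)cc2)O4)cc1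
F0 | step 22 | none | none
A1 | alternative 1 | open-chain α-diazo enone with the cycloheptene, the silyl ether at C-a and the ethynyl ether on the C-e oxygen | COc1ccc([C@@H](O[Si](C)(C)C(C)(C)C)[C@H]2c3cc(OC)cc(OC)c3[C@H](c3ccc(OC)cc3OC)CC(C(=O)C(=[N+]=[N-])[C@@H](c3cc(OC)cc(OC)c3)[C@H](c3ccc(OC)cc3)OC#C)=C2)cc1
A2 | alternative 1 | ring A phenol with the seven-membered ring and the C-d/C-e dihydrobenzofuran in place | COc1ccc([C@@H](O[Si](C)(C)C(C)(C)C)[C@H]2c3cc(OC)cc(OC)c3[C@H](c3ccc(OC)cc3OC)Cc3c2c(O)cc2c3[C@@H](c3cc(OC)cc(OC)c3)[C@H](c3ccc(OC)cc3)O2)cc1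
A3 | alternative 2 | keto aldehyde: bis-dihydrofuran with CHO on ring atom A5 and the 2,4-dimethoxybenzoyl group on ring C | COc1ccc([C@H]2Oc3cc4c(c(C=O)c3[C@@H]2c2cc(OC)cc(OC)c2C(=O)c2ccc(OC)cc2OC)[C@@H](c2cc(OC)cc(OC)c2)[C@H](c2ccc(OC)cc2)O4)cc1
A4 | alternative 2 | dibenzocycloheptene with the C-c=CH double bond | COc1ccc([C@H]2Oc3cc4c(c5c3[C@@H]2c2cc(OC)cc(OC)c2C(c2ccc(OC)cc2OC)=C5)[C@@H](c2cc(OC)cc(OC)c2)[C@H](c2ccc(OC)cc2)O4)cc1
A5 | alternative 3 | methyl 3,5-dimethoxy-2-vinylbenzoate | COC(=O)c1cc(OC)cc(OC)c1C=C
A6 | alternative 3 | 1,3-bis(benzyloxy)-5-bromobenzene | Brc1cc(OCc2ccccc2)cc(OCc2ccccc2)c1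
A7 | alternative 3 | (2,4-dimethoxyphenyl)zinc bromide | COc1ccc([Zn]Br)c(OC)c1
A8 | alternative 3 | triarylethane ester with C-c set | COC(=O)c1cc(OC)cc(OC)c1[C@H](c1ccc(OC)cc1OC)Cc1cc(OCc2ccccc2)cc(OCc2ccccc2)c1
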